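**Plan**

Retrosynthesis: remove the two ring B benzyl groups and the 3-O-methyl group, return the pyranone to a chromane-3,4-diol, then cut C3–C4 (pinacol), O1–C2 (aryl ether) and C2–C1' (aryl glyoxylate).
Enabling feature: in ring C the neighbouring atoms C3 (bearing OMe) and C4 (the C=O carbon) both carry oxygen, so C3–C4 is the central bond of a masked 1,2-diol and can be made by reductive union of two aldehyde carbons.
Forward order: rings A and B are bought as arenes. The C2–C3 unit is fixed to ring B, O1–C2 ties it to ring A, and ring C, the only ring built, closes last at C3–C4.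
Stereochemistry: the target has no stereocentre. C2, C3 and C4 are stereogenic only in racemic intermediates and are flattened when the diol is oxidised to the flavonol.

Key step: step 8

Assumption: every chiral intermediate is a racemate. Names and SMILES show one enantiomer only, so that relative configuration and the inversion in step 5 can be followed.

**Step 1**
Reactants: 1 methoxyhydroquinone (2-methoxybenzene-1,4-diol)
Product: 2 1,4-bis(benzyloxy)-2-methoxybenzene
Conditions: BnBr, K2CO3, DMF, 60 °C, N2
Reagents that add atoms: benzyl bromide, BrCc1ccccc1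
Why: Williamson ether synthesis on both phenols gives ethers that should survive organolithium, hydride, SmI2 and hypervalent iodine reagents and can be removed together by hydrogenolysis at the end.

**Step 2**
Reactants: 2 1,4-bis(benzyloxy)-2-methoxybenzene
Product: 3 1,4-bis(benzyloxy)-2-bromo-5-methoxybenzene
Conditions: NBS, MeCN, 0 °C to rt
Reagents that add atoms: N-bromosuccinimide, O=C1CCC(=O)N1Br
Why: Electrophilic aromatic bromination should go to the one open position that is para to an alkoxy group (OMe), ortho to another and not flanked on both sides, as is general for 1,2,4-trialkoxybenzenes.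

**Step 3**
Reactants: 3 1,4-bis(benzyloxy)-2-bromo-5-methoxybenzene; 4 dimethyl oxalate
Product: 6 methyl 2-[2,5-bis(benzyloxy)-4-methoxyphenyl]-2-oxoacetate, via aryllithium 5 (not isolated)
Conditions: n-BuLi, THF, −78 °C; then cannulated into excess 4, THF, −78 °C
Reagents that add atoms: none
Why: Bromine–lithium exchange followed by acylation of the aryllithium with a dialkyl oxalate is a standard aryl glyoxylate synthesis in which the cold tetrahedral adduct and inverse addition prevent double addition, and it avoids the Lewis acids of a Friedel–Crafts glyoxylation that would strip the ortho benzyl ether.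

**Step 4**
Reactants: 6 methyl 2-[2,5-bis(benzyloxy)-4-methoxyphenyl]-2-oxoacetate
Product: 7 methyl 2-[2,5-bis(benzyloxy)-4-methoxyphenyl]-2-hydroxyacetate (racemic, S drawn)
Conditions: NaBH4 (0.5 equiv), MeOH–THF, −10 °C
Reagents that add atoms: none
Why: Borohydride reduction of the activated ketone of an alpha-keto ester is much faster than attack on the ester, and hydride reaches both faces of the planar carbonyl alike, so the new carbinol centre (future C2) is racemic.

**Step 5**
Reactants: 7 methyl 2-[2,5-bis(benzyloxy)-4-methoxyphenyl]-2-hydroxyacetate; 8 2-hydroxy-3,4-dimethoxybenzaldehyde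
Product: 9 methyl 2-[2,5-bis(benzyloxy)-4-methoxyphenyl]-2-(6-formyl-2,3-dimethoxyphenoxy)acetate (racemic, R drawn)
Conditions: PPh3, DIAD, THF, 0 °C to rt
Reagents that add atoms: none
Why: Mitsunobu etherification, well known for mandelates and phenols, lets the acidic formyl-conjugated phenol displace the oxyphosphonium group by SN2 with inversion at the future C2 (of no consequence in a racemate), the ester holding back ionisation of the electron-rich benzylic centre and the base-free medium preventing aldol closure of the acidic alpha-CH onto the ortho formyl group.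

**Step 6**
Reactants: 9 methyl 2-[2,5-bis(benzyloxy)-4-methoxyphenyl]-2-(6-formyl-2,3-dimethoxyphenoxy)acetate
Product: 10 2-[2,5-bis(benzyloxy)-4-methoxyphenyl]-2-[6-(hydroxymethyl)-2,3-dimethoxyphenoxy]ethan-1-ol (racemic, R drawn)
Conditions: LiAlH4, THF, 0 °C
Reagents that add atoms: none
Why: Hydride reduction with LiAlH4 takes the ester and the aryl aldehyde to primary alcohols in one operation, leaves aryl and benzyl ethers untouched and brings both termini to one oxidation level for a single oxidation.

**Step 7**
Reactants: 10 2-[2,5-bis(benzyloxy)-4-methoxyphenyl]-2-[6-(hydroxymethyl)-2,3-dimethoxyphenoxy]ethan-1-ol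
Product: 11 2-{1-[2,5-bis(benzyloxy)-4-methoxyphenyl]-2-oxoethoxy}-3,4-dimethoxybenzaldehyde (racemic, R drawn)
Conditions: Dess–Martin periodinane (2.5 equiv), CH2Cl2, 0 °C to rt; aq NaHCO3/Na2S2O3 work-up; crude 11 used at once
Reagents that add atoms: none
Why: Dess–Martin oxidation turns both primary alcohols into aldehydes under base-free, nearly neutral conditions and stops there, which matters because the CH between aryl, aryloxy and formyl groups enolises readily.

**Step 8**
Reactants: 11 2-{1-[2,5-bis(benzyloxy)-4-methoxyphenyl]-2-oxoethoxy}-3,4-dimethoxybenzaldehyde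
Product: 12 (2R*,3S*,4S*)-2-[2,5-bis(benzyloxy)-4-methoxyphenyl]-7,8-dimethoxychromane-3,4-diol (racemic, 2,3-trans-3,4-cis)
Conditions: SmI2 (0.1 M in THF, 3 equiv), t-BuOH (3 equiv), THF, −78 °C to −20 °C, slow addition of dilute 11; aq NaHCO3 quench
Reagents that add atoms: none
Why: SmI2 passes one electron to the conjugated aryl aldehyde, the more easily reduced carbonyl, and the samarium-bound ketyl carbon (future C4) attacks the carbonyl carbon of the tethered aliphatic aldehyde (future C3), after which a second electron and protonation complete the diol. The closest known reaction type is the SmI2-mediated intramolecular pinacol coupling of 1,6-dialdehydes, which tolerates alpha-alkoxy groups, as in sugar-derived dialdehydes that close to cyclitols. Ring C closes in a 6-exo-trig mode, the oxygen of the attacked C=O staying outside the new six-membered ring. C3 and C4 should be set cis because trivalent samarium bridges both oxygens in the closing transition state, and C3 should fall trans to C2 because the bulky C2 aryl group sits pseudo-equatorial and directs the C3 oxygen to the other face. The step needs ketyl formation at the aryl aldehyde and ring closure faster than expulsion of the alpha-aryloxy group or intermolecular coupling; the benzaldehyde conjugation, the three-oxygen pocket (formyl O, O1, formyl O) that holds both carbonyl carbons on one samarium, the absence of HMPA, the low temperature and slow addition into excess SmI2 serve this end. Any mixture of diastereomers is acceptable, since C2, C3 and C4 all become sp2 in step 9.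

**Step 9**
Reactants: 12 (2R*,3S*,4S*)-2-[2,5-bis(benzyloxy)-4-methoxyphenyl]-7,8-dimethoxychromane-3,4-diol
Product: 15 2-[2,5-bis(benzyloxy)-4-methoxyphenyl]-3-hydroxy-7,8-dimethoxy-4H-chromen-4-one, via 3-hydroxychroman-4-one 13 (not isolated), via chromane-3,4-dione 14 (not isolated)
Conditions: IBX (3 equiv), DMSO, rt
Reagents that add atoms: none
Why: IBX in DMSO is known to oxidise 1,2-diols to 1,2-diketones without glycol cleavage, and the 2-aryl-3,4-dione has an acidic C2–H whose enolisation toward C3 gives the fully conjugated 3-hydroxy-4-pyranone and erases all three stereocentres.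

**Step 10**
Reactants: 15 2-[2,5-bis(benzyloxy)-4-methoxyphenyl]-3-hydroxy-7,8-dimethoxy-4H-chromen-4-one
Product: 16 2-[2,5-bis(benzyloxy)-4-methoxyphenyl]-3,7,8-trimethoxy-4H-chromen-4-one
Conditions: MeI, K2CO3, acetone, reflux
Reagents that add atoms: iodomethane, CI
Why: Williamson-type O-methylation of the only free hydroxyl, the acidic enolic 3-OH, is the standard passage from flavonols to 3-methoxyflavones.

**Step 11**
Reactants: 16 2-[2,5-bis(benzyloxy)-4-methoxyphenyl]-3,7,8-trimethoxy-4H-chromen-4-one
Product: 17 diplotrin A, 2-(2,5-dihydroxy-4-methoxyphenyl)-3,7,8-trimethoxy-4H-chromen-4-one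
Conditions: H2 (1 atm), Pd/C, EtOAc–MeOH, rt; work-up under N2
Reagents that add atoms: none
Why: Catalytic hydrogenolysis cleaves both benzyl aryl ethers while the methyl ethers and the aromatic pyranone stay intact under one atmosphere of hydrogen, and the neutral medium spares the air-sensitive hydroquinone ring B.

**Compound list**

1 | methoxyhydroquinone (2-methoxybenzene-1,4-diol) | COc1cc(O)ccc1O | starting material
2 | 1,4-bis(benzyloxy)-2-methoxybenzene | COc1cc(OCc2ccccc2)ccc1OCc1ccccc1 | intermediate
3 | 1,4-bis(benzyloxy)-2-bromo-5-methoxybenzene | COc1cc(OCc2ccccc2)c(Br)cc1OCc1ccccc1 | intermediate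
4 | dimethyl oxalate | COC(=O)C(=O)OC | starting material
5 | [2,5-bis(benzyloxy)-4-methoxyphenyl]lithium | COc1cc(OCc2ccccc2)c([Li])cc1OCc1ccccc1 | intermediate
6 | methyl 2-[2,5-bis(benzyloxy)-4-methoxyphenyl]-2-oxoacetate | COC(=O)C(=O)c1cc(OCc2ccccc2)c(OC)cc1OCc1ccccc1 | intermediate
7 | methyl 2-[2,5-bis(benzyloxy)-4-methoxyphenyl]-2-hydroxyacetate (racemic, S drawn) | O[C@H](C(=O)OC)c1cc(OCc2ccccc2)c(OC)cc1OCc1ccccc1 | intermediate
8 | 2-hydroxy-3,4-dimethoxybenzaldehyde | COc1ccc(C=O)c(O)c1OC | starting material
9 | methyl 2-[2,5-bis(benzyloxy)-4-methoxyphenyl]-2-(6-formyl-2,3-dimethoxyphenoxy)acetate (racemic, R drawn) | COc1ccc(C=O)c(O[C@@H](C(=O)OC)c2cc(OCc3ccccc3)c(OC)cc2OCc2ccccc2)c1OC | intermediate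
10 | 2-[2,5-bis(benzyloxy)-4-methoxyphenyl]-2-[6-(hydroxymethyl)-2,3-dimethoxyphenoxy]ethan-1-ol (racemic, R drawn) | COc1ccc(CO)c(O[C@@H](CO)c2cc(OCc3ccccc3)c(OC)cc2OCc2ccccc2)c1OC | intermediate
11 | 2-{1-[2,5-bis(benzyloxy)-4-methoxyphenyl]-2-oxoethoxy}-3,4-dimethoxybenzaldehyde (racemic, R drawn) | COc1ccc(C=O)c(O[C@@H](C=O)c2cc(OCc3ccccc3)c(OC)cc2OCc2ccccc2)c1OC | intermediate
12 | (2R*,3S*,4S*)-2-[2,5-bis(benzyloxy)-4-methoxyphenyl]-7,8-dimethoxychromane-3,4-diol (racemic, 2,3-trans-3,4-cis) | COc1ccc2c(c1OC)O[C@H](c1cc(OCc3ccccc3)c(OC)cc1OCc1ccccc1)[C@@H](O)[C@H]2O | intermediate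
13 | (2R*,3R*)-2-[2,5-bis(benzyloxy)-4-methoxyphenyl]-3-hydroxy-7,8-dimethoxychroman-4-one (racemic, 2,3-trans) | COc1ccc2c(c1OC)O[C@H](c1cc(OCc3ccccc3)c(OC)cc1OCc1ccccc1)[C@@H](O)C2=O | intermediate
14 | 2-[2,5-bis(benzyloxy)-4-methoxyphenyl]-7,8-dimethoxychromane-3,4-dione (racemic, R drawn) | COc1ccc2c(c1OC)O[C@H](c1cc(OCc3ccccc3)c(OC)cc1OCc1ccccc1)C(=O)C2=O | intermediate
15 | 2-[2,5-bis(benzyloxy)-4-methoxyphenyl]-3-hydroxy-7,8-dimethoxy-4H-chromen-4-one | COc1ccc2c(c1OC)oc(-c1cc(OCc3ccccc3)c(OC)cc1OCc1ccccc1)c(O)c2=O | intermediate
16 | 2-[2,5-bis(benzyloxy)-4-methoxyphenyl]-3,7,8-trimethoxy-4H-chromen-4-one | COc1ccc2c(c1OC)oc(-c1cc(OCc3ccccc3)c(OC)cc1OCc1ccccc1)c(OC)c2=O | intermediate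
17 | diplotrin A, 2-(2,5-dihydroxy-4-methoxyphenyl)-3,7,8-trimethoxy-4H-chromen-4-one | COc1cc(O)c(-c2oc3c(OC)c(OC)ccc3c(=O)c2OC)cc1O | target

Total step count: 11.
Longest linear sequence: 11 steps (1 to 17); 4 and 8 enter as purchased compounds.

**Steps most likely to fail**

Step 8 (pinacol closure).
- What may go wrong: electron transfer to the aliphatic carbonyl followed by expulsion of the aryloxide, plain reduction of the aldehydes without C–C bond formation, or intermolecular coupling.
- Fallback: ring C is built by oxidative cyclisation of a chalcone instead, setting out from 2. Vilsmeier–Haack formylation (POCl3, DMF) should give 2,5-bis(benzyloxy)-4-methoxybenzaldehyde F1. Claisen–Schmidt condensation with purchased 2'-hydroxy-3',4'-dimethoxyacetophenone (KOH, EtOH, rt) should give (E)-3-[2,5-bis(benzyloxy)-4-methoxyphenyl]-1-(2-hydroxy-3,4-dimethoxyphenyl)prop-2-en-1-one F2. Algar–Flynn–Oyamada oxidation (H2O2, NaOH, MeOH) then closes O1–C2 and installs the 3-OH. The open position ortho to the ketone on ring A favours the flavonol over the aurone. The fallback comes back to the route at 15.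

Step 7 (double oxidation to the dialdehyde).
- What may go wrong: enolisation of the doubly activated alpha-CH with aldol closure onto the neighbouring formyl group, hydration, or further oxidation during reaction and handling.
- Fallback: the aliphatic aldehyde is reached by partial reduction from the ester, and the aryl aldehyde never leaves its oxidation level. The fallback sets out from 9. Trimethyl orthoformate and catalytic p-TsOH in MeOH should give methyl 2-[2,5-bis(benzyloxy)-4-methoxyphenyl]-2-[6-(dimethoxymethyl)-2,3-dimethoxyphenoxy]acetate F3. Diisobutylaluminium hydride (i-Bu2AlH) in toluene at −78 °C should stop at the chelated tetrahedral aluminate and give, on work-up, 2-[2,5-bis(benzyloxy)-4-methoxyphenyl]-2-[6-(dimethoxymethyl)-2,3-dimethoxyphenoxy]acetaldehyde F4. PPTS in wet acetone then frees the electron-rich benzaldehyde, and the fallback comes back at 11.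

Step 5 (Mitsunobu etherification).
- What may go wrong: slow attack by the di-ortho-substituted, hydrogen-bonded phenol on a crowded secondary centre, which would let the hydrazide compete as nucleophile or the activated alcohol ionise.
- Fallback: a preformed leaving group is displaced by the phenoxide, setting out from 7. SOCl2 in CH2Cl2 should give methyl 2-[2,5-bis(benzyloxy)-4-methoxyphenyl]-2-chloroacetate F5. The potassium phenoxide of 8 (K2CO3, DMF, rt) displaces chloride by SN2, the way salicylaldehydes are commonly joined to alpha-halo arylacetates. Room temperature and a short reaction time guard against aldol closure, and the steric course is irrelevant in the racemate. The fallback comes back at 9.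

**Further compounds**

F1 | step 8 | 2,5-bis(benzyloxy)-4-methoxybenzaldehyde | COc1cc(OCc2ccccc2)c(C=O)cc1OCc1ccccc1
F2 | step 8 | (E)-3-[2,5-bis(benzyloxy)-4-methoxyphenyl]-1-(2-hydroxy-3,4-dimethoxyphenyl)prop-2-en-1-one | COc1ccc(C(=O)/C=C/c2cc(OCc3ccccc3)c(OC)cc2OCc2ccccc2)c(O)c1OC
F3 | step 7 | methyl 2-[2,5-bis(benzyloxy)-4-methoxyphenyl]-2-[6-(dimethoxymethyl)-2,3-dimethoxyphenoxy]acetate (racemic, R drawn) | COc1ccc(C(OC)OC)c(O[C@@H](C(=O)OC)c2cc(OCc3ccccc3)c(OC)cc2OCc2ccccc2)c1OC
F4 | step 7 | 2-[2,5-bis(benzyloxy)-4-methoxyphenyl]-2-[6-(dimethoxymethyl)-2,3-dimethoxyphenoxy]acetaldehyde (racemic, R drawn) | COc1ccc(C(OC)OC)c(O[C@@H](C=O)c2cc(OCc3ccccc3)c(OC)cc2OCc2ccccc2)c1OC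
F5 | step 5 | methyl 2-[2,5-bis(benzyloxy)-4-methoxyphenyl]-2-chloroacetate (racemic, S drawn) | Cl[C@H](C(=O)OC)c1cc(OCc2ccccc2)c(OC)cc1OCc1ccccc1
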